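**Retrosynthetic overview** (carotenoid numbering: ring C1–C6, chain C7–C15, primed numbers on the acyclic half)

1. The target is all-E (6R)-7',8'-dihydro-ε,ψ-carotene (α-zeacarotene). Its only ring, the 2,6,6-trimethylcyclohex-2-ene ring that carries C6, is never formed in the route: it is bought with its stereocentre as (R)-α-ionone.
2. Key disconnection: the C10'–C11' single bond of the terminal diene C9'(CH3)=C10'H–C11'H=C12'H of the octaene. Both carbons are traced back to terminal alkyne carbons (C13 dienyne 5 and C26 hexaenyne 12), so both are born as donor alkenyl-metal carbons of like polarity. They are joined in one telescoped operation: syn-methylalumination of 5, syn-hydrozirconation then iodinolysis (polarity reversal) of 12, and Pd/Zn Negishi coupling.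
3. Enabling feature: at C9'=C10' the C19' methyl is cis to C11', and at C11'=C12' C10' is trans to C13'. This is exactly the pattern written by syn addition of CH3–Al across C9'≡C10' and of H–Zr across C12'≡C11'. The saturated C7'–C8' link keeps the alkyne of 5 out of conjugation, and the 9'E geometry, which has no thermodynamic bias (CH3 against CH2 on C9'), is fixed kinetically.
4. Hexaenyne 12 comes from Colvin homologation of the C25 aldehyde 11. Aldehyde 11 comes from a Wittig reaction (C11=C12) of the C15 phosphonium salt 8 with the C10 dialdehyde 9; salt 8 is made from (R)-α-ionone with vinylmagnesium bromide, then PPh3·HBr.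
5. Dienyne 5 comes from SN2 alkylation of lithiated 1-(trimethylsilyl)propyne with geranyl bromide, then desilylation.

Key step: step 7

Assumption: (R)-α-ionone (6) is bought as the single enantiomer; the ring stereocentre of the target is 6R and every stereo-defined double bond is E.

**Step 1**
Reactants: 1 geranyl bromide; 2 1-(trimethylsilyl)propyne
Product: 4 trimethyl[(5E)-6,10-dimethylundeca-5,9-dien-1-ynyl]silane, via 3-(trimethylsilyl)prop-2-ynyllithium 3 (not isolated)
Conditions: 2, n-BuLi, THF, −78 → −20 °C; then 1, −78 → 0 °C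
Reagents that add atoms: none
Why: SN2 alkylation of a propargyllithium by a primary allylic bromide should give the skipped enyne, because the silyl group blocks the acetylenic position and the geranyl 2E double bond is not involved.

**Step 2**
Reactants: 4 trimethyl[(5E)-6,10-dimethylundeca-5,9-dien-1-ynyl]silane
Product: 5 (5E)-6,10-dimethylundeca-5,9-dien-1-yne
Conditions: K2CO3 (cat.), MeOH, 23 °C
Reagents that add atoms: none
Why: Base-catalysed protodesilylation (methanolysis of the C(sp)–Si bond) should free the terminal alkyne without touching the two trisubstituted alkenes.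

**Step 3**
Reactants: 6 (R)-α-ionone
Product: 7 (1E)-3-methyl-1-[(1R)-2,6,6-trimethylcyclohex-2-en-1-yl]penta-1,4-dien-3-ol (vinyl-α-ionol; both carbinol epimers)
Conditions: CH2=CHMgBr, THF, −20 → 0 °C; aq. NH4Cl
Reagents that add atoms: vinylmagnesium bromide, C=C[Mg]Br
Why: Grignard 1,2-addition to the enone carbonyl should give the tertiary bis-allylic alcohol; its carbinol centre forms as a mixture that does not matter because it becomes sp2 in step 4, and C6 is not touched at low temperature.

**Step 4**
Reactants: 7 vinyl-α-ionol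
Product: 8 [(2E,4E)-3-methyl-5-[(1R)-2,6,6-trimethylcyclohex-2-en-1-yl]penta-2,4-dienyl]triphenylphosphonium bromide
Conditions: PPh3·HBr, MeOH, 23 °C; recrystallisation
Reagents that add atoms: triphenylphosphine hydrobromide, [Br-].[PH+](c1ccccc1)(c1ccccc1)c1ccccc1
Why: Acid-mediated ionisation of the tertiary allylic alcohol and capture of the pentadienyl cation by PPh3 at the unhindered primary terminus (allylic transposition, the classical C15 Wittig-salt synthesis) should give the conjugated salt, whose 9E isomer is favoured and crystallises.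

**Step 5**
Reactants: 8 C15 phosphonium bromide; 9 (2E,4E,6E)-2,7-dimethylocta-2,4,6-trienedial
Product: 11 (6R)-12'-apo-ε-caroten-12'-al, via phosphorus ylide 10 (not isolated)
Conditions: 9 (3 equiv), NaOMe (1.05 equiv, slow addition), CH2Cl2/MeOH, −10 → 23 °C, dark; then heptane, 80 °C; crystallisation
Reagents that add atoms: none
Why: Wittig olefination of the semistabilised allylic ylide at one formyl group of the symmetric dialdehyde (excess 9 suppresses double olefination) should form C11=C12 as an E/Z mixture, which heating funnels to E because the 11Z isomer is the sterically hindered cis form.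

**Step 6**
Reactants: 11 (6R)-12'-apo-ε-caroten-12'-al
Product: 12 (3E,5E,7E,9E,11E,13E)-3,8,12-trimethyl-14-[(1R)-2,6,6-trimethylcyclohex-2-en-1-yl]tetradeca-3,5,7,9,11,13-hexaen-1-yne
Conditions: Me3SiCHN2, LiN(i-Pr)2, THF, −78 °C; then 11, −78 → 0 °C, dark
Reagents that add atoms: (trimethylsilyl)diazomethane, C[Si](C)(C)C=[N+]=[N-]
Why: The Colvin rearrangement (1,2-addition of the lithiated diazo reagent, Peterson-type elimination, loss of N2 and 1,2-hydrogen shift) should turn the formyl group into the terminal alkyne in one step, and it avoids the methanol conjugate addition that Ohira–Bestmann conditions cause with enals.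

**Step 7**
Reactants: 5 (5E)-6,10-dimethylundeca-5,9-dien-1-yne; 12 C26 hexaenyne
Product: 16 (6R)-7',8'-dihydro-ε,ψ-carotene (α-zeacarotene; all-E), via alkenylalane 13 (not isolated), via alkenylzirconocene 14 (not isolated), via heptaenyl iodide 15 (not isolated)
Conditions: (a) 5 (1.5 equiv), Me3Al, Cp2ZrCl2 (0.25 equiv), CH2Cl2, 0 → 23 °C; volatiles off, THF; (b) 12, Cp2Zr(H)Cl (1.05 equiv), THF, 23 °C, dark; then I2 (1.0 equiv), −78 °C; (c) solution (b) into (a), ZnCl2 (0.5 equiv), Pd2(dba)3 (2.5 mol %), P(2-furyl)3 (10 mol %), THF, 23 °C, dark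
Reagents that add atoms: trimethylaluminium, C[Al](C)C
Why: Zr-catalysed syn-methylalumination (Negishi carboalumination) of the terminal alkyne of 5 puts CH3 on C9' and Al on C10' on the same side, and syn-hydrozirconation of the terminal alkyne of 12 puts Zr on C11' trans to C13', so that C10' and C11' are both nucleophilic alkenyl-metal carbons of like polarity. Iodinolysis of the C–Zr bond with retention reverses the polarity of C11' in the flask; oxidative addition of this C–I bond to zerovalent palladium, Al-to-Zn-to-Pd transmetalation of 13 and reductive elimination then should close the C10'–C11' bond with retention at both alkenes. The closest known reaction type is the Pd/Zn-catalysed Negishi alkenyl–alkenyl coupling of carboalumination-derived alkenylalanes with alkenyl halides, as applied to carotenoid polyenes, together with hydrozirconation–iodination of conjugated enynes. No ring is closed and no stereocentre is created; the new stereo-elements are the 9'E and 11'E double bonds, each fixed by the syn-stereospecificity of its metalation and by retention in every later event, while C6 is remote and meets neither base nor protic acid. The step needs regioselective metalation (metal on the terminal carbon, secured by the monosubstituted alkynes and by the saturated C7'–C8' link that insulates the alkyne of 5), chemoselectivity (the trisubstituted and the internal conjugated alkenes should be inert to Me3Al/Cp2ZrCl2 and to one equivalent of Cp2Zr(H)Cl) and cross- over homo-coupling (secured by the distinct donor and acceptor roles, with 13 in excess). Kinetic control is essential because CH3 and CH2 on C9' are nearly equal in size, so no equilibration could deliver the 9'E isomer.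

**Compound list**

1 | geranyl bromide, (2E)-1-bromo-3,7-dimethylocta-2,6-diene | CC(C)=CCC/C(C)=C/CBr | starting material
2 | 1-(trimethylsilyl)propyne | CC#C[Si](C)(C)C | starting material
3 | 3-(trimethylsilyl)prop-2-ynyllithium | [Li]CC#C[Si](C)(C)C | intermediate
4 | trimethyl[(5E)-6,10-dimethylundeca-5,9-dien-1-ynyl]silane | CC(C)=CCC/C(C)=C/CCC#C[Si](C)(C)C | intermediate
5 | (5E)-6,10-dimethylundeca-5,9-dien-1-yne | CC(C)=CCC/C(C)=C/CCC#C | intermediate
6 | (R)-α-ionone | CC(=O)/C=C/[C@H]1C(C)=CCCC1(C)C | starting material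
7 | (1E)-3-methyl-1-[(1R)-2,6,6-trimethylcyclohex-2-en-1-yl]penta-1,4-dien-3-ol (vinyl-α-ionol, carbinol epimers) | C=CC(C)(O)/C=C/[C@H]1C(C)=CCCC1(C)C | intermediate
8 | [(2E,4E)-3-methyl-5-[(1R)-2,6,6-trimethylcyclohex-2-en-1-yl]penta-2,4-dienyl]triphenylphosphonium bromide | [Br-].c1ccccc1[P+](c1ccccc1)(c1ccccc1)C/C=C(C)/C=C/[C@H]1C(C)=CCCC1(C)C | intermediate
9 | (2E,4E,6E)-2,7-dimethylocta-2,4,6-trienedial (C10 dialdehyde) | O=C/C(C)=C/C=C/C=C(C)/C=O | starting material
10 | phosphorus ylide of 8, [(2E,4E)-3-methyl-5-[(1R)-2,6,6-trimethylcyclohex-2-en-1-yl]penta-2,4-dienylidene]triphenylphosphorane | c1ccccc1P(c1ccccc1)(c1ccccc1)=C/C=C(C)/C=C/[C@H]1C(C)=CCCC1(C)C | intermediate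
11 | (6R)-12'-apo-ε-caroten-12'-al, (2E,4E,6E,8E,10E,12E)-2,7,11-trimethyl-13-[(1R)-2,6,6-trimethylcyclohex-2-en-1-yl]trideca-2,4,6,8,10,12-hexaenal | O=C/C(C)=C/C=C/C=C(C)/C=C/C=C(C)/C=C/[C@H]1C(C)=CCCC1(C)C | intermediate
12 | (3E,5E,7E,9E,11E,13E)-3,8,12-trimethyl-14-[(1R)-2,6,6-trimethylcyclohex-2-en-1-yl]tetradeca-3,5,7,9,11,13-hexaen-1-yne | C#C/C(C)=C/C=C/C=C(C)/C=C/C=C(C)/C=C/[C@H]1C(C)=CCCC1(C)C | intermediate
13 | dimethyl[(1E,5E)-2,6,10-trimethylundeca-1,5,9-trienyl]alumane | CC(C)=CCC/C(C)=C/CC/C(C)=C/[Al](C)C | intermediate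
14 | chlorobis(cyclopentadienyl)[(1E,3E,5E,7E,9E,11E,13E)-3,8,12-trimethyl-14-[(1R)-2,6,6-trimethylcyclohex-2-en-1-yl]tetradeca-1,3,5,7,9,11,13-heptaenyl]zirconium | Cl[Zr](C1C=CC=C1)(C1C=CC=C1)/C=C/C(C)=C/C=C/C=C(C)/C=C/C=C(C)/C=C/[C@H]1C(C)=CCCC1(C)C | intermediate
15 | (1R)-1-[(1E,3E,5E,7E,9E,11E,13E)-14-iodo-3,7,12-trimethyltetradeca-1,3,5,7,9,11,13-heptaenyl]-2,6,6-trimethylcyclohex-2-ene | I/C=C/C(C)=C/C=C/C=C(C)/C=C/C=C(C)/C=C/[C@H]1C(C)=CCCC1(C)C | intermediate
16 | (6R)-7',8'-dihydro-ε,ψ-carotene (α-zeacarotene), all-E | CC(C)=CCC/C(C)=C/CC/C(C)=C/C=C/C(C)=C/C=C/C=C(C)/C=C/C=C(C)/C=C/[C@H]1C(C)=CCCC1(C)C | target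

**Step count and risks**

Total step count: 7. Longest linear sequence: 5 steps (steps 3, 4, 5, 6, 7, from 6 to 16).

Steps most likely to fail:

Step 7. Risks: the heptaene may undergo iodine-promoted E/Z scrambling or degradation during the in-flask iodinolysis; homocoupling may compete; transmetalation may be incomplete in the three-metal telescoped sequence. The fallback sets out from 5 and 12 and comes back at 16. Dienyne 5 is methylaluminated as in step 7(a), via 13, and the alane is quenched with I2 (THF, −30 °C) to give, after isolation, (1E,5E)-1-iodo-2,6,10-trimethylundeca-1,5,9-triene F1. Hexaenyne 12 is hydroborated with pinacolborane under catalysis by Cp2Zr(H)Cl and Et3N to the isolable (E)-heptaenyl pinacol boronate F2. Suzuki–Miyaura coupling of F1 and F2 (Pd(PPh3)4, aq. KOH, THF, 23 °C, dark) should give 16. In this way the polyene never meets iodine and both partners are purified before the union of C10' and C11'.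

Step 6. Risks: the lithiated diazo reagent may attack along the conjugated chain (conjugate addition or cycloaddition), and vinylogous deprotonation at C6 may erode the configuration. The fallback sets out from 11 and comes back at 12. Ramirez dibromo-olefination of 11 (CBr4, PPh3, Et3N, CH2Cl2, 0 °C, dark) gives the 1,1-dibromo-olefin F3. Treatment with n-BuLi (2.1 equiv, THF, −78 °C; Corey–Fuchs, Fritsch–Buttenberg–Wiechell rearrangement) gives the lithium acetylide F4, and a water quench returns 12.

Step 5. Risks: double olefination of the dialdehyde, incomplete thermal Z-to-E funnelling at C11=C12, and methoxide-induced vinylogous deprotonation at C6 of the polyenal. The fallback sets out from 9 and 8 and comes back at 11. Dialdehyde 9 is first mono-protected (HC(OMe)3, cat. p-TsOH, MeOH, −20 °C, separation from bis-acetal) as (2E,4E,6E)-8,8-dimethoxy-2,7-dimethylocta-2,4,6-trienal F5. Wittig reaction of ylide 10 (from 8, NaOMe) with F5 should give the C25 dimethyl acetal F6 without any double olefination and with no free polyenal exposed to base. Mild hydrolysis (aq. oxalic acid, THF, 23 °C) followed by the thermal equilibration returns 11.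

**Further compounds**

F1 | step 7 | (1E,5E)-1-iodo-2,6,10-trimethylundeca-1,5,9-triene | CC(C)=CCC/C(C)=C/CC/C(C)=C/I
F2 | step 7 | 2-[(1E,3E,5E,7E,9E,11E,13E)-3,8,12-trimethyl-14-[(1R)-2,6,6-trimethylcyclohex-2-en-1-yl]tetradeca-1,3,5,7,9,11,13-heptaenyl]-4,4,5,5-tetramethyl-1,3,2-dioxaborolane | CC1(C)OB(/C=C/C(C)=C/C=C/C=C(C)/C=C/C=C(C)/C=C/[C@H]2C(C)=CCCC2(C)C)OC1(C)C
F3 | step 6 | (1R)-1-[(1E,3E,5E,7E,9E,11E)-14,14-dibromo-3,7,12-trimethyltetradeca-1,3,5,7,9,11,13-heptaenyl]-2,6,6-trimethylcyclohex-2-ene | BrC(Br)=C/C(C)=C/C=C/C=C(C)/C=C/C=C(C)/C=C/[C@H]1C(C)=CCCC1(C)C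
F4 | step 6 | lithium acetylide of 12 | [Li]C#C/C(C)=C/C=C/C=C(C)/C=C/C=C(C)/C=C/[C@H]1C(C)=CCCC1(C)C
F5 | step 5 | (2E,4E,6E)-8,8-dimethoxy-2,7-dimethylocta-2,4,6-trienal | O=C/C(C)=C/C=C/C=C(C)/C(OC)OC
F6 | step 5 | (6R)-12'-apo-ε-caroten-12'-al dimethyl acetal | COC(OC)/C(C)=C/C=C/C=C(C)/C=C/C=C(C)/C=C/[C@H]1C(C)=CCCC1(C)C
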